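**Strategy**

Everything rests on cutting the C2–C3 bond of ring C. C2 carries O1 and ring B and lies β to the C4 carbonyl, so it can be held at the acetal level, bridging O1 and the enol oxygen on C4 in a 2-aryl-4-methylene-1,3-benzodioxine. Under a chiral silylium catalyst this racemic enol acetal opens at C2 and the enol carbon C3 re-bonds to it; that single operation makes C2–C3, completes ring C and fixes the only stereocenter as 2S from both enantiomers. The precursor is the tetrakis-O-triisopropylsilyl 6-farnesyl enol acetal 15, whose ring A derives from a mirror-symmetric 4-farnesyl-3,5-disilyloxyphenol, which fixes the farnesyl position and its 2E,6E geometry.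

Key step: step 9

**Remarks on the chemistry (assumptions and design choices)**

- Abbreviations: TIPS = triisopropylsilyl; farnesyl = (2E,6E)-3,7,11-trimethyldodeca-2,6,10-trien-1-yl. Chromanone numbering is used (O1, C2, C3, C4, C4a, C5–C8, C8a); ring A is the benzo ring, ring B the 2-aryl group, ring C the pyranone.
- Structures: 15 and 17 are consistent with the target (farnesyl on C6; C2 of 17 and 18 is S, with O1 > C1′ > C3 > H). One point is refined: with a silylium Lewis acid the ring-opened species is an oxocarbenium ion carrying a neutral enol silane (16) and paired with the chiral anion, not a free enolate.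
- The farnesyl group is attached by SN2 alkylation of an aryllithium. An oxygen-to-carbon Claisen–Cope transfer is avoided because its Cope step would rebuild the C2″=C3″ double bond from a quaternary carbon bearing methyl and a chain of similar size, without control of the E geometry, and would compete with branched ortho transfer to C8.
- O1 is defined by symmetry, not by selective protection: it is introduced para to the farnesyl site of a symmetric arene, and the carbonyl carbon is then placed on either of two equivalent ortho positions.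
- All four phenols carry the same non-acetal silyl ether, since a second O,O-acetal or an acyl group would compete for the silylium ion. TIPS is chosen because it resists migration from oxygen to a neighbouring lithiated carbon.
- Assumption: one antipode of the confined catalyst should deliver 2S; which one does so has to be established by experiment.

**Route**

Step 1
Reactants: 1 2-bromobenzene-1,3-diol (2-bromoresorcinol)
Product: 2 2-bromo-1,3-bis(triisopropylsilyloxy)benzene
Conditions: TIPSCl (2.4 equiv), imidazole (5 equiv), DMF, 25 → 40 °C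
Reagents that add atoms: chlorotriisopropylsilane (TIPSCl), CC(C)[Si](Cl)(C(C)C)C(C)C
Why: Imidazole-promoted silylation of phenols is routine even next to bromine, and the bulky TIPS groups are chosen to survive the organolithium, oxidation and Lewis acid steps that follow.

Step 2
Reactants: 2 2-bromo-1,3-bis(triisopropylsilyloxy)benzene
Product: 4 4-bromo-3,5-bis(triisopropylsilyloxy)phenol, via aryl pinacol boronate 3 (not isolated)
Conditions: [Ir(OMe)(cod)]2 (1.5 mol%), 4,4′-di-tert-butyl-2,2′-bipyridine (3 mol%), HBpin (1.5 equiv), THF, 60 °C; evaporate; then Oxone (KHSO5), acetone–H2O, 25 °C, 10 min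
Reagents that add atoms: pinacolborane, CC1(C)OBOC1(C)C (boron is held only in the not-isolated 3); potassium peroxymonosulfate, [K+].[O-]S(=O)(=O)OO (supplies the phenol oxygen)
Why: Iridium-catalysed aromatic C–H borylation is governed by sterics and can only reach C5, the one C–H without an ortho substituent, and peroxymonosulfate oxidation of the C–B bond in the same pot (borylation–oxidation sequence) places the future O1 on the symmetry axis para to bromine without touching the aryl bromide or the silyl ethers.

Step 3
Reactants: 4 4-bromo-3,5-bis(triisopropylsilyloxy)phenol; 5 (2E,6E)-farnesyl bromide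
Product: 7 4-[(2E,6E)-farnesyl]-3,5-bis(triisopropylsilyloxy)phenol, via dilithiated phenoxide 6 (not isolated)
Conditions: t-BuLi (3.1 equiv), Et2O–THF, −78 °C; CuBr·SMe2 (10 mol%), then 5 (1.05 equiv), −78 → −20 °C; H2O
Reagents that add atoms: tert-butyllithium, [Li]C(C)(C)C (lithium is held only in the not-isolated 6)
Why: Bromine–lithium exchange on the lithium phenoxide gives an aryllithium that is alkylated at C1 of the allylic bromide under copper catalysis (SN2 allylation of an organometallic), so the farnesyl group lands between the two silyloxy groups with its 2E,6E geometry untouched, and the bulky TIPS groups suppress the 1,3 migration of silicon from oxygen to the lithiated carbon at −78 °C.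

Step 4
Reactants: 7 4-[(2E,6E)-farnesyl]-3,5-bis(triisopropylsilyloxy)phenol
Product: 9 3-[(2E,6E)-farnesyl]-6-hydroxy-2,4-bis(triisopropylsilyloxy)benzaldehyde, via benzylic alcohol 8 (not isolated)
Conditions: MgCl2 (2 equiv), Et3N (4 equiv), (CH2O)n (6 equiv), THF, 65 °C; dilute aqueous citric acid work-up
Reagents that add atoms: paraformaldehyde (as formaldehyde), C=O
Why: The magnesium-mediated ortho-formylation of phenols (Casnati–Skattebøl reaction) delivers formaldehyde only to a carbon next to the magnesium phenoxide and then oxidises the benzylic alcohol 8 by hydride transfer to a second formaldehyde, and since both ortho positions of 7 are equivalent a single salicylaldehyde is expected under these non-acidic conditions.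

Step 5
Reactants: 9 3-[(2E,6E)-farnesyl]-6-hydroxy-2,4-bis(triisopropylsilyloxy)benzaldehyde
Product: 10 3-[(2E,6E)-farnesyl]-6-hydroxy-2,4-bis(triisopropylsilyloxy)benzoic acid
Conditions: NaClO2 (3 equiv), NaH2PO4 (3 equiv), 2-methyl-2-butene (30 equiv), t-BuOH–THF–H2O, 0 → 20 °C; used without heating
Reagents that add atoms: sodium chlorite, [Na+].[O-]Cl=O
Why: Pinnick oxidation turns the aldehyde into the carboxylic acid at a pH of about 4, and the large excess of 2-methyl-2-butene traps hypochlorous acid before it can attack the three trisubstituted alkenes or the electron-rich ring.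

Step 6
Reactants: 11 3,5-dihydroxybenzaldehyde
Product: 12 3,5-bis(triisopropylsilyloxy)benzaldehyde
Conditions: TIPSCl (2.4 equiv), imidazole (5 equiv), DMF, 25 °C
Reagents that add atoms: chlorotriisopropylsilane (TIPSCl), CC(C)[Si](Cl)(C(C)C)C(C)C
Why: Imidazole-promoted silylation of the two unhindered phenols is routine and leaves the aldehyde untouched.

Step 7
Reactants: 10 3-[(2E,6E)-farnesyl]-6-hydroxy-2,4-bis(triisopropylsilyloxy)benzoic acid; 12 3,5-bis(triisopropylsilyloxy)benzaldehyde
Product: 14 rac-6-[(2E,6E)-farnesyl]-5,7-bis(triisopropylsilyloxy)-2-[3,5-bis(triisopropylsilyloxy)phenyl]-4H-1,3-benzodioxin-4-one, via bis-trimethylsilyl derivative 13 (not isolated)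
Conditions: N,O-bis(trimethylsilyl)acetamide (1.5 equiv), CH2Cl2, 25 °C; then 12 (1.1 equiv), TMSOTf (10 mol%), 2,6-di-tert-butyl-4-methylpyridine (10 mol%), −78 → −30 °C; Et3N quench
Reagents that add atoms: N,O-bis(trimethylsilyl)acetamide, CC(=N[Si](C)(C)C)O[Si](C)(C)C (silicon is held only in the not-isolated 13)
Why: Silyl-transfer acetalisation of the Noyori type: the silyl ester and silyl ether of 13 add to the TMSOTf-activated aldehyde with loss of hexamethyldisiloxane to close the six-membered acylal under aprotic low-temperature conditions that spare the triene and the aryl silyl ethers; only the phenol that becomes O1 is free, so only one ring can form, and C2 arises as a racemate, which is intended.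

Step 8
Reactants: 14 rac-6-[(2E,6E)-farnesyl]-5,7-bis(triisopropylsilyloxy)-2-[3,5-bis(triisopropylsilyloxy)phenyl]-4H-1,3-benzodioxin-4-one
Product: 15 rac-6-[(2E,6E)-farnesyl]-4-methylene-5,7-bis(triisopropylsilyloxy)-2-[3,5-bis(triisopropylsilyloxy)phenyl]-4H-1,3-benzodioxine
Conditions: Cp2TiMe2 (3 equiv), toluene–THF, 70 °C, dark; filtration through basic Al2O3 with Et3N-doped eluent
Reagents that add atoms: dimethyltitanocene Cp2TiMe2, C[Ti](C)(C1C=CC=C1)C1C=CC=C1 (supplies the CH2 carbon)
Why: Petasis methylenation: on heating, Cp2TiMe2 gives Cp2Ti=CH2, which converts the lactone carbonyl into the exocyclic enol ether through an oxatitanacyclobutane under conditions that are neither acidic nor basic and tolerate the acetal carbon, the silyl ethers and the trisubstituted alkenes.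

Step 9
Reactants: 15 rac-6-[(2E,6E)-farnesyl]-4-methylene-5,7-bis(triisopropylsilyloxy)-2-[3,5-bis(triisopropylsilyloxy)phenyl]-4H-1,3-benzodioxine
Product: 17 (2S)-6-[(2E,6E)-farnesyl]-5,7-bis(triisopropylsilyloxy)-2-[3,5-bis(triisopropylsilyloxy)phenyl]chroman-4-one, via oxocarbenium enol silane 16 (not isolated)
Conditions: BINOL-derived N-triflyl imidodiphosphorimidate acid (IDPi–H, 5 mol%, antipode chosen by screening) pre-silylated with methallyltrimethylsilane (15 mol%), toluene, 25 °C; then 15 added slowly at −78 °C (0.02 M), −78 → −60 °C; Et3N quench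
Reagents that add atoms: none
Why: Proposed new method: the pre-formed silylium–imidodiphosphorimidate ion pair silylates the enol ether oxygen O3, and the C2–O3 bond ionises because the cation at C2 is stabilised by O1 and ring B, giving oxocarbenium 16 with a pendant trimethylsilyl enol ether and the chiral anion as counterion; C3 of the enol silane then adds to C2 (an intramolecular Mukaiyama-type addition) and the silylated ketone passes the silyl cation to the next molecule, so no reagent is consumed. The closest known reaction types are the Me2AlCl-promoted Petasis–Ferrier rearrangement of 4-methylene-1,3-dioxanes to tetrahydropyran-4-ones and chiral-anion-directed additions of enol silanes to oxocarbenium ions generated from acetals. Ring C closes in the 6-(enolendo)-endo-trig mode, with C3 and C4 of the enol and the O1=C2 bond of the electrophile all inside the new ring, which is a favoured closure. The C2 stereocenter of the racemic acetal is lost in planar 16, whose mirror-image conformers should interconvert by rotation about C4a–C4 and by reversible re-closure at O3 faster than the slower C–C bond formation, so both enantiomers of 15 pass through one intermediate and the face of C2 that C3 attacks is set by the confined chiral anion alone (catalyst control). The step needs carbon instead of oxygen recombination, ionisation instead of protonation of the 1,1-disubstituted enol ether, and no crossover between molecules; these are secured by the irreversible C–C bond formation, by the proton-free pre-silylated catalyst, by high dilution at low temperature, and by having every phenol capped as a non-acetal silyl ether. Regiochemistry is not at stake, because the O1–C8a and O1–C2 bonds are never broken and O5 and O7 are blocked, so closure through another oxygen (the 8-farnesyl series) or an open chalcone cannot arise.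

Step 10
Reactants: 17 (2S)-6-[(2E,6E)-farnesyl]-5,7-bis(triisopropylsilyloxy)-2-[3,5-bis(triisopropylsilyloxy)phenyl]chroman-4-one
Product: 18 (2S)-2-(3,5-dihydroxyphenyl)-6-[(2E,6E)-farnesyl]-5,7-dihydroxychroman-4-one (CNP0186816.1)
Conditions: Bu4NF (6 equiv), AcOH (6 equiv), THF, 0 → 20 °C
Reagents that add atoms: none
Why: Fluoride-mediated desilylation cleaves all four aryl silyl ethers, and the equimolar acetic acid protonates each phenoxide as it forms, so that the flavanone cannot open by E1cB elimination to the achiral chalcone and the C2 configuration set in step 9 is retained.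

**Compound list**

1 | 2-bromobenzene-1,3-diol (2-bromoresorcinol) | Oc1cccc(O)c1Br | starting material
2 | 2-bromo-1,3-bis(triisopropylsilyloxy)benzene | Brc1c(O[Si](C(C)C)(C(C)C)C(C)C)cccc1O[Si](C(C)C)(C(C)C)C(C)C | intermediate
3 | 2-[4-bromo-3,5-bis(triisopropylsilyloxy)phenyl]-4,4,5,5-tetramethyl-1,3,2-dioxaborolane | CC1(C)OB(OC1(C)C)c1cc(O[Si](C(C)C)(C(C)C)C(C)C)c(Br)c(O[Si](C(C)C)(C(C)C)C(C)C)c1 | intermediate (not isolated)
4 | 4-bromo-3,5-bis(triisopropylsilyloxy)phenol | Oc1cc(O[Si](C(C)C)(C(C)C)C(C)C)c(Br)c(O[Si](C(C)C)(C(C)C)C(C)C)c1 | intermediate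
5 | (2E,6E)-farnesyl bromide | CC(C)=CCC/C(C)=C/CC/C(C)=C/CBr | starting material
6 | lithium 4-lithio-3,5-bis(triisopropylsilyloxy)phenoxide | [Li]Oc1cc(O[Si](C(C)C)(C(C)C)C(C)C)c([Li])c(O[Si](C(C)C)(C(C)C)C(C)C)c1 | intermediate (not isolated)
7 | 4-[(2E,6E)-farnesyl]-3,5-bis(triisopropylsilyloxy)phenol | CC(C)=CCC/C(C)=C/CC/C(C)=C/Cc1c(O[Si](C(C)C)(C(C)C)C(C)C)cc(O)cc1O[Si](C(C)C)(C(C)C)C(C)C | intermediate
8 | 4-[(2E,6E)-farnesyl]-2-(hydroxymethyl)-3,5-bis(triisopropylsilyloxy)phenol | CC(C)=CCC/C(C)=C/CC/C(C)=C/Cc1c(O[Si](C(C)C)(C(C)C)C(C)C)cc(O)c(CO)c1O[Si](C(C)C)(C(C)C)C(C)C | intermediate (not isolated)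
9 | 3-[(2E,6E)-farnesyl]-6-hydroxy-2,4-bis(triisopropylsilyloxy)benzaldehyde | CC(C)=CCC/C(C)=C/CC/C(C)=C/Cc1c(O[Si](C(C)C)(C(C)C)C(C)C)cc(O)c(C=O)c1O[Si](C(C)C)(C(C)C)C(C)C | intermediate
10 | 3-[(2E,6E)-farnesyl]-6-hydroxy-2,4-bis(triisopropylsilyloxy)benzoic acid | CC(C)=CCC/C(C)=C/CC/C(C)=C/Cc1c(O[Si](C(C)C)(C(C)C)C(C)C)cc(O)c(C(=O)O)c1O[Si](C(C)C)(C(C)C)C(C)C | intermediate
11 | 3,5-dihydroxybenzaldehyde | O=Cc1cc(O)cc(O)c1 | starting material
12 | 3,5-bis(triisopropylsilyloxy)benzaldehyde | O=Cc1cc(O[Si](C(C)C)(C(C)C)C(C)C)cc(O[Si](C(C)C)(C(C)C)C(C)C)c1 | intermediate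
13 | trimethylsilyl 3-[(2E,6E)-farnesyl]-2,4-bis(triisopropylsilyloxy)-6-(trimethylsilyloxy)benzoate | CC(C)=CCC/C(C)=C/CC/C(C)=C/Cc1c(O[Si](C(C)C)(C(C)C)C(C)C)cc(O[Si](C)(C)C)c(C(=O)O[Si](C)(C)C)c1O[Si](C(C)C)(C(C)C)C(C)C | intermediate (not isolated)
14 | rac-6-[(2E,6E)-farnesyl]-5,7-bis(triisopropylsilyloxy)-2-[3,5-bis(triisopropylsilyloxy)phenyl]-4H-1,3-benzodioxin-4-one | CC(C)=CCC/C(C)=C/CC/C(C)=C/Cc1c(O[Si](C(C)C)(C(C)C)C(C)C)cc2c(c1O[Si](C(C)C)(C(C)C)C(C)C)C(=O)OC(c1cc(O[Si](C(C)C)(C(C)C)C(C)C)cc(O[Si](C(C)C)(C(C)C)C(C)C)c1)O2 | intermediate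
15 | rac-6-[(2E,6E)-farnesyl]-4-methylene-5,7-bis(triisopropylsilyloxy)-2-[3,5-bis(triisopropylsilyloxy)phenyl]-4H-1,3-benzodioxine (precursor of the key step) | CC(C)=CCC/C(C)=C/CC/C(C)=C/Cc1c(O[Si](C(C)C)(C(C)C)C(C)C)cc2c(c1O[Si](C(C)C)(C(C)C)C(C)C)C(=C)OC(c1cc(O[Si](C(C)C)(C(C)C)C(C)C)cc(O[Si](C(C)C)(C(C)C)C(C)C)c1)O2 | intermediate
16 | [3,5-bis(triisopropylsilyloxy)benzylidene]{4-[(2E,6E)-farnesyl]-3,5-bis(triisopropylsilyloxy)-2-[1-(trimethylsilyloxy)vinyl]phenyl}oxonium, paired with the imidodiphosphorimidate anion | CC(C)=CCC/C(C)=C/CC/C(C)=C/Cc1c(O[Si](C(C)C)(C(C)C)C(C)C)cc([O+]=Cc2cc(O[Si](C(C)C)(C(C)C)C(C)C)cc(O[Si](C(C)C)(C(C)C)C(C)C)c2)c(C(=C)O[Si](C)(C)C)c1O[Si](C(C)C)(C(C)C)C(C)C | intermediate (not isolated)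
17 | (2S)-6-[(2E,6E)-farnesyl]-5,7-bis(triisopropylsilyloxy)-2-[3,5-bis(triisopropylsilyloxy)phenyl]chroman-4-one (product of the key step) | CC(C)=CCC/C(C)=C/CC/C(C)=C/Cc1c(O[Si](C(C)C)(C(C)C)C(C)C)cc2c(c1O[Si](C(C)C)(C(C)C)C(C)C)C(=O)C[C@@H](c1cc(O[Si](C(C)C)(C(C)C)C(C)C)cc(O[Si](C(C)C)(C(C)C)C(C)C)c1)O2 | intermediate
18 | (2S)-2-(3,5-dihydroxyphenyl)-6-[(2E,6E)-farnesyl]-5,7-dihydroxychroman-4-one (CNP0186816.1) | CC(C)=CCC/C(C)=C/CC/C(C)=C/Cc1c(O)cc2c(c1O)C(=O)C[C@@H](c1cc(O)cc(O)c1)O2 | target

**Step count**

Total: 10 steps. Longest linear sequence: 9 steps (1 to 18 through steps 1–5 and 7–10); step 6 is a one-step side branch.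

**Steps most likely to fail, with fallbacks**

Step 9 (key step). What may go wrong:
- poor facial selectivity, because the very large, heavily silylated substrate may not sit inside the confined anion;
- collapse of the ion pair before its conformers equilibrate, so that each enantiomer of 15 keeps a memory of its acetal configuration and the product is formed with little enantiomeric excess;
- protonation of the enol ether by traces of acid, leading to hydrolysis;
- slow turnover, because the silylated ketone holds the silyl cation.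

The fallback uses known chemistry only; it sets out from 15 and returns at 17. Mild acid hydrolysis of 15 (PPTS, wet THF, 25 °C) should protonate the enol ether and release the methyl ketone 1-{3-[(2E,6E)-farnesyl]-6-hydroxy-2,4-bis(triisopropylsilyloxy)phenyl}ethan-1-one F1 together with aldehyde 12. A pyrrolidine-promoted Claisen–Schmidt condensation of F1 with 12 (EtOH–THF, 50 °C) should give the 2′-hydroxychalcone F2. In the same pot F2 should close by oxa-Michael addition of the only free phenol, so that again only the 6-farnesyl series is possible, to the racemic flavanone rac-6-[(2E,6E)-farnesyl]-5,7-bis(triisopropylsilyloxy)-2-[3,5-bis(triisopropylsilyloxy)phenyl]chroman-4-one F3. A kinetic resolution by Noyori-type asymmetric transfer hydrogenation (RuCl(p-cymene)[TsDPEN] in the antipode that reduces the 2R ketone faster, HCO2H–Et3N, EtOAc, 25 °C, stopped near half conversion) should consume the unwanted enantiomer as the cis-(2R,4R)-flavan-4-ol F4 and leave (S)-17, which is separated by chromatography and taken into step 10.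

Step 3 (farnesylation). What may go wrong:
- migration of a silyl group from oxygen to the lithiated carbon;
- elimination of HBr from the allylic bromide by the hindered aryllithium;
- alkylation of the phenoxide oxygen on warming.

The fallback avoids a carbanion; it sets out from 4 and returns at 7. Tributyl[(2E,6E)-farnesyl]stannane F5 is prepared from 5 and Bu3SnLi (THF, −78 °C). A Stille coupling of 4 with F5 (Pd2(dba)3, P(t-Bu)3, dioxane, 90 °C) should transfer the allyl group at its α-carbon with the E geometry kept, and the free phenol is tolerated.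

Step 7 (acetalisation). What may go wrong:
- incomplete condensation, because the acylal re-ionises under the silyl triflate;
- triflic acid traces that start cyclisation of the triene;
- decarboxylation of the electron-rich hydroxy acid.

The fallback replaces silyl transfer by an acetal exchange under thermodynamic control; it sets out from 10 and 12 and returns at 14. Aldehyde 12 is converted into 1-(dimethoxymethyl)-3,5-bis(triisopropylsilyloxy)benzene F6 (HC(OMe)3, PPTS cat., MeOH, 25 °C). F6 is then exchanged with hydroxy acid 10 (PPTS cat., toluene, 5 Å molecular sieves, 40 °C, methanol removed as it forms) to give 14.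

**Further compounds**

F1 | step 9 | 1-{3-[(2E,6E)-farnesyl]-6-hydroxy-2,4-bis(triisopropylsilyloxy)phenyl}ethan-1-one | CC(C)=CCC/C(C)=C/CC/C(C)=C/Cc1c(O[Si](C(C)C)(C(C)C)C(C)C)cc(O)c(C(C)=O)c1O[Si](C(C)C)(C(C)C)C(C)C
F2 | step 9 | (E)-3-[3,5-bis(triisopropylsilyloxy)phenyl]-1-{3-[(2E,6E)-farnesyl]-6-hydroxy-2,4-bis(triisopropylsilyloxy)phenyl}prop-2-en-1-one | CC(C)=CCC/C(C)=C/CC/C(C)=C/Cc1c(O[Si](C(C)C)(C(C)C)C(C)C)cc(O)c(C(=O)/C=C/c2cc(O[Si](C(C)C)(C(C)C)C(C)C)cc(O[Si](C(C)C)(C(C)C)C(C)C)c2)c1O[Si](C(C)C)(C(C)C)C(C)C
F3 | step 9 | rac-6-[(2E,6E)-farnesyl]-5,7-bis(triisopropylsilyloxy)-2-[3,5-bis(triisopropylsilyloxy)phenyl]chroman-4-one | CC(C)=CCC/C(C)=C/CC/C(C)=C/Cc1c(O[Si](C(C)C)(C(C)C)C(C)C)cc2c(c1O[Si](C(C)C)(C(C)C)C(C)C)C(=O)CC(c1cc(O[Si](C(C)C)(C(C)C)C(C)C)cc(O[Si](C(C)C)(C(C)C)C(C)C)c1)O2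
F4 | step 9 | (2R,4R)-6-[(2E,6E)-farnesyl]-5,7-bis(triisopropylsilyloxy)-2-[3,5-bis(triisopropylsilyloxy)phenyl]chroman-4-ol (cis) | CC(C)=CCC/C(C)=C/CC/C(C)=C/Cc1c(O[Si](C(C)C)(C(C)C)C(C)C)cc2c(c1O[Si](C(C)C)(C(C)C)C(C)C)[C@H](O)C[C@H](c1cc(O[Si](C(C)C)(C(C)C)C(C)C)cc(O[Si](C(C)C)(C(C)C)C(C)C)c1)O2
F5 | step 3 | tributyl[(2E,6E)-farnesyl]stannane | CC(C)=CCC/C(C)=C/CC/C(C)=C/C[Sn](CCCC)(CCCC)CCCC
F6 | step 7 | 1-(dimethoxymethyl)-3,5-bis(triisopropylsilyloxy)benzene | COC(OC)c1cc(O[Si](C(C)C)(C(C)C)C(C)C)cc(O[Si](C(C)C)(C(C)C)C(C)C)c1
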